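**Plan**

Numbering: tetralin C1 bears the pendant syringyl ring C, C2 and C3 bear CH2OH, C4 is CH2, and C4a/C8a belong to the fused arene ring A. Ring B is the saturated ring.
Retrosynthesis: three benzyl groups are removed and C3-CH2OH is taken back to CHO. Ring B is then cut at C2-C3 and at C1-C8a together, giving a 3-arylpropanal (ring A, C4, C3, CHO) and an O-benzylated sinapyl alcohol (ring C, C1=C2, CH2O).
Enabling feature: C3 is alpha to a latent aldehyde and two atoms from ring A, whose C8a is ortho and para to methoxy groups, and C1 is benzylic to electron-rich ring C. A radical cation at C3 can therefore add to C2, and the C1 cation that follows is caught by C8a.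
Forward: syringaldehyde is benzylated, homologated and reduced to one cinnamyl alcohol, which supplies both partners (O-benzylation, redox isomerisation). Ring B forms in one oxidative formal [4+2], and reduction and hydrogenolysis finish the route.
Stereochemistry: C3 comes from a chiral imidazolidinone catalyst, C2 from the open transition state of the radical addition relative to C3, and C1 from the chair-like ring closure (all-trans).

Key step: step 6

Assumption: the target SMILES is read as the all-trans (1S,2R,3R) isomer in the numbering above, that is (+)-lyoniresinol.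
Remark: the catalyst of step 6 is commercial (2S,5S)-5-benzyl-2-tert-butyl-3-methylimidazolidin-4-one, SMILES CN1[C@H](N[C@@H](Cc2ccccc2)C1=O)C(C)(C)C, used as its CF3CO2H salt.

Step 1
Reactants: 1 syringaldehyde (4-hydroxy-3,5-dimethoxybenzaldehyde)
Product: 2 4-(benzyloxy)-3,5-dimethoxybenzaldehyde
Conditions: BnBr, K2CO3, DMF, 60 °C
Reagents that add atoms: benzyl bromide, BrCc1ccccc1
Why: Williamson ether synthesis on the acidic para-formyl phenol masks it against the later oxidant with a group that leaves in the final hydrogenolysis.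

Step 2
Reactants: 2 4-(benzyloxy)-3,5-dimethoxybenzaldehyde
Product: 3 ethyl (E)-3-[4-(benzyloxy)-3,5-dimethoxyphenyl]prop-2-enoate
Conditions: Ph3P=CHCO2Et, toluene, 90 °C
Reagents that add atoms: ethyl (triphenylphosphoranylidene)acetate, CCOC(=O)C=P(c1ccccc1)(c1ccccc1)c1ccccc1
Why: Wittig olefination of an aromatic aldehyde with a stabilised ylide should give the E-cinnamate.

Step 3
Reactants: 3 ethyl (E)-3-[4-(benzyloxy)-3,5-dimethoxyphenyl]prop-2-enoate
Product: 4 (E)-3-[4-(benzyloxy)-3,5-dimethoxyphenyl]prop-2-en-1-ol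
Conditions: i-Bu2AlH (2.5 equiv), CH2Cl2, -78 to 0 °C; aq. potassium sodium tartrate
Reagents that add atoms: none
Why: 1,2-reduction of an alpha,beta-unsaturated ester with i-Bu2AlH should give the allylic alcohol without touching the alkene or the benzyl ether.

Step 4
Reactants: 4 (E)-3-[4-(benzyloxy)-3,5-dimethoxyphenyl]prop-2-en-1-ol
Product: 5 2-(benzyloxy)-5-[(E)-3-(benzyloxy)prop-1-en-1-yl]-1,3-dimethoxybenzene
Conditions: NaH, BnBr, Bu4NI (cat.), THF, 0 °C to rt
Reagents that add atoms: benzyl bromide, BrCc1ccccc1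
Why: Williamson etherification of the alkoxide runs under basic conditions, which avoid ionisation of the acid-sensitive electron-rich cinnamyl system.

Step 5
Reactants: 4 (E)-3-[4-(benzyloxy)-3,5-dimethoxyphenyl]prop-2-en-1-ol
Product: 6 3-[4-(benzyloxy)-3,5-dimethoxyphenyl]propanal
Conditions: CpRuCl(PPh3)2 (5 mol %), Et3NHPF6 (10 mol %), dioxane, 100 °C
Reagents that add atoms: none
Why: Ruthenium-catalysed redox isomerisation of a primary allylic alcohol (beta-hydride elimination to a bound enal, hydride return to the beta carbon) should give the saturated aldehyde and leave the aryl benzyl ether intact.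

Step 6
Reactants: 5 2-(benzyloxy)-5-[(E)-3-(benzyloxy)prop-1-en-1-yl]-1,3-dimethoxybenzene (2 equiv); 6 3-[4-(benzyloxy)-3,5-dimethoxyphenyl]propanal
Product: 9 (2R,3R,4S)-6-(benzyloxy)-4-[4-(benzyloxy)-3,5-dimethoxyphenyl]-3-[(benzyloxy)methyl]-5,7-dimethoxy-1,2,3,4-tetrahydronaphthalene-2-carbaldehyde, via enamine 7 (not isolated), via benzylic cation 8 (not isolated)
Conditions: (2S,5S)-5-benzyl-2-tert-butyl-3-methylimidazolidin-4-one·CF3CO2H (20 mol %), Fe(phen)3(SbF6)3 (2.5 equiv), Na2HPO4 (2.5 equiv), MeCN/DME, -30 °C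
Reagents that add atoms: none
Why: The catalyst condenses with 6 to the E-enamine 7, the outer-sphere trivalent iron oxidant removes one electron to give a three-pi-electron radical cation, its electrophilic alpha carbon (C3) adds to the aryl-remote alkene carbon of 5 (C2), a second electron transfer turns the benzylic radical into the syringyl-stabilised cation 8 (radical-polar crossover), C8a of ring A attacks C1, and proton loss with hydrolysis of the iminium ion frees 9 and the catalyst. The closest known reaction type is the enantioselective organo-SOMO cascade cycloaddition (formal [4+2]) of 3-arylpropanals with styrenes, which joins two carbons that are both nucleophilic in closed-shell chemistry. Ring B, the only ring closed, forms by a 6-endo Friedel-Crafts attack (the C4a-C8a pi bond lies inside the new ring) through a chair-like transition state. C3 is controlled by the catalyst, whose benzyl and tert-butyl groups cover the Re face of the enamine carbon so that bonding at the Si face should give 3R; C2 is controlled by an open staggered transition state in which the styrenyl carbon stands anti to the bulky iminium carbon and CH2OBn takes the sector next to the alpha hydrogen, which should give the 2,3-trans relation; C1 is controlled by the chair-like closure that places ring C pseudo-equatorial and trans to CH2OBn. The step needs chemoselective oxidation of the enamine beside a styrene and two trialkoxyarenes, secured by the much lower oxidation potential of 7 and by a coordinatively saturated, non-Lewis-acidic oxidant that also spares the cinnamyl ether, and it needs regioselective addition at C2, secured by benzylic stabilisation at C1. The site of arylation is unambiguous because the two ortho positions of ring A are equivalent and each is ortho and para to a methoxy group, and direct alpha-arylation of 7 is excluded because it would close a four-membered ring.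

Step 7
Reactants: 9 (2R,3R,4S)-6-(benzyloxy)-4-[4-(benzyloxy)-3,5-dimethoxyphenyl]-3-[(benzyloxy)methyl]-5,7-dimethoxy-1,2,3,4-tetrahydronaphthalene-2-carbaldehyde
Product: 10 {(2R,3R,4S)-6-(benzyloxy)-4-[4-(benzyloxy)-3,5-dimethoxyphenyl]-3-[(benzyloxy)methyl]-5,7-dimethoxy-1,2,3,4-tetrahydronaphthalen-2-yl}methanol
Conditions: NaBH4, MeOH/CH2Cl2, 0 °C
Reagents that add atoms: none
Why: Borohydride reduction of the aldehyde is fast at low temperature and removes the only epimerisable centre (C3, already in its more stable equatorial arrangement) without creating a new stereocenter.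

Step 8
Reactants: 10 {(2R,3R,4S)-6-(benzyloxy)-4-[4-(benzyloxy)-3,5-dimethoxyphenyl]-3-[(benzyloxy)methyl]-5,7-dimethoxy-1,2,3,4-tetrahydronaphthalen-2-yl}methanol
Product: 11 (+)-lyoniresinol, (6R,7R,8S)-8-(4-hydroxy-3,5-dimethoxyphenyl)-6,7-bis(hydroxymethyl)-1,3-dimethoxy-5,6,7,8-tetrahydronaphthalen-2-ol
Conditions: H2 (1 atm), Pd/C (10 wt %), EtOAc/MeOH, rt
Reagents that add atoms: none
Why: Catalytic hydrogenolysis should cleave the two aryl benzyl ethers and the alkyl benzyl ether in one operation, while the methyl ethers, the diarylmethine C1 and all three stereocenters are inert.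

**Compound list**

1 | syringaldehyde (4-hydroxy-3,5-dimethoxybenzaldehyde) | COc1cc(C=O)cc(OC)c1O | starting material
2 | 4-(benzyloxy)-3,5-dimethoxybenzaldehyde | COc1cc(C=O)cc(OC)c1OCc1ccccc1 | intermediate
3 | ethyl (E)-3-[4-(benzyloxy)-3,5-dimethoxyphenyl]prop-2-enoate | CCOC(=O)/C=C/c1cc(OC)c(OCc2ccccc2)c(OC)c1 | intermediate
4 | (E)-3-[4-(benzyloxy)-3,5-dimethoxyphenyl]prop-2-en-1-ol | OC/C=C/c1cc(OC)c(OCc2ccccc2)c(OC)c1 | intermediate
5 | 2-(benzyloxy)-5-[(E)-3-(benzyloxy)prop-1-en-1-yl]-1,3-dimethoxybenzene | C(OC/C=C/c1cc(OC)c(OCc2ccccc2)c(OC)c1)c1ccccc1 | intermediate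
6 | 3-[4-(benzyloxy)-3,5-dimethoxyphenyl]propanal | O=CCCc1cc(OC)c(OCc2ccccc2)c(OC)c1 | intermediate
7 | catalyst-bound E-enamine of aldehyde 6 (not isolated) | CN1[C@H](N(/C=C/Cc2cc(OC)c(OCc3ccccc3)c(OC)c2)[C@@H](Cc2ccccc2)C1=O)C(C)(C)C | intermediate
8 | catalyst-bound open-chain iminium ion carrying the C1 benzylic cation, C2-C3 bond formed (not isolated) | CN1[C@H]([N+](=C[C@H](Cc2cc(OC)c(OCc3ccccc3)c(OC)c2)[C@H](COCc2ccccc2)[CH+]c2cc(OC)c(OCc3ccccc3)c(OC)c2)[C@@H](Cc2ccccc2)C1=O)C(C)(C)C | intermediate
9 | (2R,3R,4S)-6-(benzyloxy)-4-[4-(benzyloxy)-3,5-dimethoxyphenyl]-3-[(benzyloxy)methyl]-5,7-dimethoxy-1,2,3,4-tetrahydronaphthalene-2-carbaldehyde | COc1cc([C@H]2c3c(cc(OC)c(OCc4ccccc4)c3OC)C[C@@H](C=O)[C@@H]2COCc2ccccc2)cc(OC)c1OCc1ccccc1 | intermediate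
10 | {(2R,3R,4S)-6-(benzyloxy)-4-[4-(benzyloxy)-3,5-dimethoxyphenyl]-3-[(benzyloxy)methyl]-5,7-dimethoxy-1,2,3,4-tetrahydronaphthalen-2-yl}methanol | COc1cc([C@H]2c3c(cc(OC)c(OCc4ccccc4)c3OC)C[C@@H](CO)[C@@H]2COCc2ccccc2)cc(OC)c1OCc1ccccc1 | intermediate
11 | (+)-lyoniresinol | COc1cc([C@H]2c3c(cc(OC)c(O)c3OC)C[C@@H](CO)[C@@H]2CO)cc(OC)c1O | target

Total step count: 8. Longest linear sequence: 7 (steps 1, 2, 3, then 4 or 5, then 6, 7, 8).

**Steps most likely to fail**

Step 6. Three things may go wrong:
- The radical cation may add only slowly to a beta-substituted styrene.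
- Facial selectivity at the alkene carbon that becomes C2 may be poor.
- The styrene may be consumed by competing oxidation and oligomerisation.

The fallback makes the two bonds in separate, known operations. It sets out from 6 and comes back at 11.
- Pinnick oxidation (NaClO2, NaH2PO4, 2-methyl-2-butene, t-BuOH/H2O) should give 3-[4-(benzyloxy)-3,5-dimethoxyphenyl]propanoic acid F1.
- Activation as the mixed anhydride (t-BuCOCl, Et3N), followed by LiCl and (S)-4-benzyl-1,3-oxazolidin-2-one, should give (S)-4-benzyl-3-{3-[4-(benzyloxy)-3,5-dimethoxyphenyl]propanoyl}-1,3-oxazolidin-2-one F2.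
- Oxidative homocoupling of its lithium enolate (LiN(i-Pr)2, THF, -78 °C, then CuCl2) forms the C2-C3 bond. Each enolate reacts on the face away from the auxiliary benzyl group, which should give (2R,3R)-2,3-bis[4-(benzyloxy)-3,5-dimethoxybenzyl]-1,4-bis[(S)-4-benzyl-2-oxo-1,3-oxazolidin-3-yl]butane-1,4-dione F3.
- LiBH4 in THF/MeOH should give (2R,3R)-2,3-bis[4-(benzyloxy)-3,5-dimethoxybenzyl]butane-1,4-diol F4.
- Hydrogenolysis (H2, Pd/C) should give (2R,3R)-2,3-bis(4-hydroxy-3,5-dimethoxybenzyl)butane-1,4-diol F5.
- One equivalent of DDQ dehydrogenates one para-hydroxybenzyl unit to its quinone methide. The remote hydroxyl closes it to (+)-5,5'-dimethoxylariciresinol F6.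
- CF3CO2H in CH2Cl2 at 0 °C re-ionises the benzylic C-O bond, and ring A closes C1-C8a trans to C2 to give 11.

Step 5. The ruthenium catalyst may be deactivated, the electron-rich cinnamyl alcohol may ionise at 100 °C, or the product aldehyde may self-condense. The fallback sets out from 3 and comes back at 6.
- Conjugate reduction with nickel boride (NiCl2·6H2O, NaBH4, MeOH/THF, 0 °C) should give ethyl 3-[4-(benzyloxy)-3,5-dimethoxyphenyl]propanoate F7.
- Partial reduction with i-Bu2AlH (1.05 equiv, toluene, -78 °C) should stop at aldehyde 6.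

Step 8. Cleavage of the aryl benzyl ethers, each flanked by two methoxy groups, may be incomplete, and the polar product may adsorb on and slow the heterogeneous catalyst. The fallback sets out from 10 and comes back at 11. It replaces reductive hydrogenolysis by Lewis-acid debenzylation with a cation scavenger (BCl3, pentamethylbenzene, CH2Cl2, -78 °C). This removes benzyl groups as benzyl cations and should spare the methyl ethers at that temperature.

**Further compounds**

F1 | step 6 | 3-[4-(benzyloxy)-3,5-dimethoxyphenyl]propanoic acid | OC(=O)CCc1cc(OC)c(OCc2ccccc2)c(OC)c1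
F2 | step 6 | (S)-4-benzyl-3-{3-[4-(benzyloxy)-3,5-dimethoxyphenyl]propanoyl}-1,3-oxazolidin-2-one | O=C(CCc1cc(OC)c(OCc2ccccc2)c(OC)c1)N1[C@@H](Cc2ccccc2)COC1=O
F3 | step 6 | (2R,3R)-2,3-bis[4-(benzyloxy)-3,5-dimethoxybenzyl]-1,4-bis[(S)-4-benzyl-2-oxo-1,3-oxazolidin-3-yl]butane-1,4-dione | O=C(N1[C@@H](Cc2ccccc2)COC1=O)[C@H](Cc1cc(OC)c(OCc2ccccc2)c(OC)c1)[C@@H](Cc1cc(OC)c(OCc2ccccc2)c(OC)c1)C(=O)N1[C@@H](Cc2ccccc2)COC1=O
F4 | step 6 | (2R,3R)-2,3-bis[4-(benzyloxy)-3,5-dimethoxybenzyl]butane-1,4-diol | OC[C@H](Cc1cc(OC)c(OCc2ccccc2)c(OC)c1)[C@@H](Cc1cc(OC)c(OCc2ccccc2)c(OC)c1)CO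
F5 | step 6 | (2R,3R)-2,3-bis(4-hydroxy-3,5-dimethoxybenzyl)butane-1,4-diol | OC[C@H](Cc1cc(OC)c(O)c(OC)c1)[C@@H](Cc1cc(OC)c(O)c(OC)c1)CO
F6 | step 6 | (+)-5,5'-dimethoxylariciresinol | COc1cc(C[C@H]2CO[C@@H]([C@H]2CO)c2cc(OC)c(O)c(OC)c2)cc(OC)c1O
F7 | step 5 | ethyl 3-[4-(benzyloxy)-3,5-dimethoxyphenyl]propanoate | CCOC(=O)CCc1cc(OC)c(OCc2ccccc2)c(OC)c1
F0 | step 8 | none | none
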